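Ring A of the flavone is a benzene without any C–H, whose four adjacent oxygen-bearing carbons C5–C8 sit between the fusion atoms C4a and C8a. This pattern is the four-carbon core of dimethyl squarate joined to one C=C bond, so ring A is disconnected to the squarate and the C5=C6 alkene of a preformed 2-aryl-3-benzyloxy-4-pyranone (ring C, built from furan by oxidative ring expansion). Heating the 4-hydroxy-4-pyranonyl-cyclobutenone adduct opens the four-membered ring and recloses it as the 5,8-dihydroxy-6,7-dimethoxy benzo ring, delivering the whole chromone bicycle with every oxygen in place in one operation. Methylation of the free 8-OH and hydrogenolysis finish the synthesis.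

Key step: step 8

Assumption: every stereocentre formed on the way (in 4, 5, 6, 7, 12 and 14) is carried as a racemate or diastereomer mixture, because each of these carbons ends as an sp2 carbon of the achiral target.

Step 1
Reactants: 1 furan; 2 3,4-bis(benzyloxy)benzaldehyde
Product: 4 [3,4-bis(benzyloxy)phenyl](furan-2-yl)methanol (racemic), via 2-furyllithium 3 (not isolated)
Conditions: furan (1.2 equiv), n-BuLi (1.1 equiv), THF, −78 to 0 °C; then 2, −78 °C to rt; aq. NH4Cl
Reagents that add atoms: none
Why: α-Lithiation of furan followed by 1,2-addition of the 2-furyllithium to the aryl aldehyde is a standard organolithium carbonyl addition; the carbinol stereocentre forms racemic and is destroyed later.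

Step 2
Reactants: 4 [3,4-bis(benzyloxy)phenyl](furan-2-yl)methanol
Product: 5 2-[3,4-bis(benzyloxy)phenyl]-6-hydroxy-2H-pyran-3(6H)-one (mixture of diastereomers)
Conditions: NBS (1.05 equiv), NaHCO3, THF/H2O (4:1), 0 °C
Reagents that add atoms: water, O
Why: Achmatowicz rearrangement, in which oxidation of the furan (far more nucleophilic toward NBS than the dialkoxybenzene in the buffered medium), hydrolysis to the cis-enedione and ring closure by the carbinol oxygen give the pyranone hemiacetal; C2 and C6 form as an inconsequential mixture.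

Step 3
Reactants: 5 2-[3,4-bis(benzyloxy)phenyl]-6-hydroxy-2H-pyran-3(6H)-one
Product: 6 2-[3,4-bis(benzyloxy)phenyl]-6-methoxy-2H-pyran-3(6H)-one (mixture of diastereomers)
Conditions: HC(OMe)3 (3 equiv), BF3·OEt2 (cat.), CH2Cl2, 0 °C
Reagents that add atoms: trimethyl orthoformate, COC(OC)OC
Why: Acid-catalysed acetal exchange through the ring oxocarbenium ion (Fischer-type glycosidation, the orthoformate scavenging water) caps the base-labile hemiacetal before the alkaline oxidation; the anomeric mixture is carried on.

Step 4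
Reactants: 6 2-[3,4-bis(benzyloxy)phenyl]-6-methoxy-2H-pyran-3(6H)-one
Product: 7 4-[3,4-bis(benzyloxy)phenyl]-2-methoxy-3,7-dioxabicyclo[4.1.0]heptan-5-one (the 4,5-epoxide of 6; mixture of diastereomers)
Conditions: 30% H2O2, NaOH (0.2 equiv), MeOH, 0 °C
Reagents that add atoms: hydrogen peroxide, OO
Why: Weitz–Scheffer nucleophilic epoxidation (conjugate addition of hydroperoxide to the electron-poor enone and closure of the enolate) leaves the electron-rich arene and the benzyl ethers alone; the epoxide should form mainly anti to the 6-methoxy group, but every new stereocentre is lost in step 5.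

Step 5
Reactants: 7 4-[3,4-bis(benzyloxy)phenyl]-2-methoxy-3,7-dioxabicyclo[4.1.0]heptan-5-one
Product: 8 2-[3,4-bis(benzyloxy)phenyl]-3-hydroxy-4H-pyran-4-one
Conditions: p-TsOH·H2O (0.2 equiv), 1,4-dioxane/H2O (9:1), 80 °C
Reagents that add atoms: none
Why: Acid-promoted isomerization of the α,β-epoxy ketone to the 3,4-dione level (epoxide opening at C5, C4 becoming a carbonyl), β-elimination of methanol across C5–C6 and enolization toward C2 should give the 3-hydroxy-4-pyranone, the established laboratory route from 6-alkoxy-2H-pyran-3(6H)-ones to maltol-type pyranones.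

Step 6
Reactants: 8 2-[3,4-bis(benzyloxy)phenyl]-3-hydroxy-4H-pyran-4-one
Product: 9 3-(benzyloxy)-2-[3,4-bis(benzyloxy)phenyl]-4H-pyran-4-one
Conditions: BnBr (1.2 equiv), K2CO3, DMF, rt
Reagents that add atoms: benzyl bromide, BrCc1ccccc1
Why: Williamson etherification of the acidic enolic 3-OH (routine for maltol-type hydroxypyranones) removes the acidic proton before metalation and adds a third benzyl group that leaves together with the other two in the last step.

Step 7
Reactants: 9 3-(benzyloxy)-2-[3,4-bis(benzyloxy)phenyl]-4H-pyran-4-one; 10 dimethyl squarate (3,4-dimethoxycyclobut-3-ene-1,2-dione)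
Product: 12 4-{5-(benzyloxy)-6-[3,4-bis(benzyloxy)phenyl]-4-oxo-4H-pyran-2-yl}-4-hydroxy-2,3-dimethoxycyclobut-2-en-1-one (racemic), via 6-lithio-4-pyranone 11 (not isolated)
Conditions: LiTMP (1.1 equiv, from 2,2,6,6-tetramethylpiperidine and n-BuLi), THF, −78 °C, 10 min; then 10 (1.2 equiv) in THF, −78 °C; aq. NH4Cl at −78 °C
Reagents that add atoms: none
Why: Proposed new method: deprotonative lithiation of a monocyclic 4-pyranone at C6–H followed by 1,2-addition to a squarate carbonyl; C6–H is the sp2 C–H next to the ring oxygen and β to the carbonyl, acidified in the same way as C2–H of chromones, which hindered lithium amides remove at −78 °C (closest known reaction type: C2 lithiation of chromones by LiTMP with electrophile trapping, combined with the standard 1,2-addition of aryl- and alkenyllithiums to dialkyl squarates); the α-oxygenated vinyllithium 11 is kept cold and consumed at once to outrun ring opening or self-addition, the two squarate carbonyls are equivalent so no regiochemical question arises, and the new quaternary carbinol centre forms racemic and is erased in step 8.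

Step 8
Reactants: 12 4-{5-(benzyloxy)-6-[3,4-bis(benzyloxy)phenyl]-4-oxo-4H-pyran-2-yl}-4-hydroxy-2,3-dimethoxycyclobut-2-en-1-one
Product: 15 3-(benzyloxy)-2-[3,4-bis(benzyloxy)phenyl]-5,8-dihydroxy-6,7-dimethoxy-4H-chromen-4-one, via (Z)-dienylketene 13 (not isolated), via 4aH-chromene-4,5-dione 14 (not isolated)
Conditions: degassed toluene, reflux (110 °C), argon
Reagents that add atoms: none
Why: Moore rearrangement: thermal conrotatory 4π ring opening cleaves the cyclobutenone C1–C4 bond to dienylketene 13, whose ketene carbon (future C5) then bonds to pyranone C5 (future C4a) in a 6π electrocyclization, and enolization of the doubly carbonyl-activated C4a–H of dienone 14 aromatizes the new ring to hydroquinone 15. The closest known reaction type is the thermolysis of 4-alkenyl- and 4-(hetero)aryl-4-hydroxy-2,3-dialkoxycyclobutenones, made from squarate esters and organolithiums, to 2,3-dialkoxyhydroquinones. The one ring closed is carbocyclic ring A (C5–C6–C7–C8–C8a–C4a), formed by a thermally allowed disrotatory 6π electrocyclization of the ketene–diene unit. No stereocentre results, since the racemic carbinol carbon becomes aromatic C8 and the transient sp3 C4a of 14 is lost on tautomerization. The step needs the torquoselectivity that turns the hydroxyl outward and the pyranonyl group inward, next to the ketene, which the strong outward preference of an oxygen donor on the breaking bond secures; the site of annulation needs no control, because C5 is the only alkene terminus attached at C6 and, as the β-carbon of the O1–C6=C5 enol ether, it is electronically matched to the electrophilic ketene carbon. Exclusion of oxygen should keep the electron-rich hydroquinone from being oxidized at the 5,8-positions.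

Step 9
Reactants: 15 3-(benzyloxy)-2-[3,4-bis(benzyloxy)phenyl]-5,8-dihydroxy-6,7-dimethoxy-4H-chromen-4-one
Product: 16 3-(benzyloxy)-2-[3,4-bis(benzyloxy)phenyl]-5-hydroxy-6,7,8-trimethoxy-4H-chromen-4-one
Conditions: MeI (1.1 equiv), K2CO3 (1.5 equiv), acetone, rt, argon
Reagents that add atoms: iodomethane, CI
Why: Chemoselective Williamson O-methylation, since the 5-OH is locked in a hydrogen bond to the C4 carbonyl and is much less nucleophilic, so one equivalent of iodomethane under mild carbonate conditions should alkylate only the free 8-OH, the usual behaviour of 5-hydroxyflavones on partial methylation.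

Step 10
Reactants: 16 3-(benzyloxy)-2-[3,4-bis(benzyloxy)phenyl]-5-hydroxy-6,7,8-trimethoxy-4H-chromen-4-one
Product: 17 2-(3,4-dihydroxyphenyl)-3,5-dihydroxy-6,7,8-trimethoxy-4H-chromen-4-one (3,5,3',4'-tetrahydroxy-6,7,8-trimethoxyflavone)
Conditions: H2 (1 atm), 10% Pd/C, THF/MeOH, rt
Reagents that add atoms: none
Why: Catalytic hydrogenolysis cleaves the three benzylic C–O bonds under neutral conditions that do not touch the methyl ethers or the chromone core, a standard final deprotection of benzylated flavonols.

Compound list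
1 | furan | c1ccoc1 | starting material
2 | 3,4-bis(benzyloxy)benzaldehyde | O=Cc1ccc(OCc2ccccc2)c(OCc2ccccc2)c1 | starting material
3 | 2-furyllithium | [Li]c1ccco1 | intermediate
4 | [3,4-bis(benzyloxy)phenyl](furan-2-yl)methanol (racemic) | OC(c1ccco1)c1ccc(OCc2ccccc2)c(OCc2ccccc2)c1 | intermediate
5 | 2-[3,4-bis(benzyloxy)phenyl]-6-hydroxy-2H-pyran-3(6H)-one (mixture of diastereomers) | O=C1C=CC(O)OC1c1ccc(OCc2ccccc2)c(OCc2ccccc2)c1 | intermediate
6 | 2-[3,4-bis(benzyloxy)phenyl]-6-methoxy-2H-pyran-3(6H)-one (mixture of diastereomers) | COC1C=CC(=O)C(c2ccc(OCc3ccccc3)c(OCc3ccccc3)c2)O1 | intermediate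
7 | 4-[3,4-bis(benzyloxy)phenyl]-2-methoxy-3,7-dioxabicyclo[4.1.0]heptan-5-one (mixture of diastereomers) | COC1OC(c2ccc(OCc3ccccc3)c(OCc3ccccc3)c2)C(=O)C2OC12 | intermediate
8 | 2-[3,4-bis(benzyloxy)phenyl]-3-hydroxy-4H-pyran-4-one | O=c1ccoc(-c2ccc(OCc3ccccc3)c(OCc3ccccc3)c2)c1O | intermediate
9 | 3-(benzyloxy)-2-[3,4-bis(benzyloxy)phenyl]-4H-pyran-4-one | O=c1ccoc(-c2ccc(OCc3ccccc3)c(OCc3ccccc3)c2)c1OCc1ccccc1 | intermediate
10 | dimethyl squarate (3,4-dimethoxycyclobut-3-ene-1,2-dione) | COC1=C(OC)C(=O)C1=O | starting material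
11 | 3-(benzyloxy)-2-[3,4-bis(benzyloxy)phenyl]-6-lithio-4H-pyran-4-one | [Li]c1cc(=O)c(OCc2ccccc2)c(-c2ccc(OCc3ccccc3)c(OCc3ccccc3)c2)o1 | intermediate
12 | 4-{5-(benzyloxy)-6-[3,4-bis(benzyloxy)phenyl]-4-oxo-4H-pyran-2-yl}-4-hydroxy-2,3-dimethoxycyclobut-2-en-1-one (racemic) | COC1=C(OC)C(O)(c2cc(=O)c(OCc3ccccc3)c(-c3ccc(OCc4ccccc4)c(OCc4ccccc4)c3)o2)C1=O | intermediate
13 | (3Z)-4-{5-(benzyloxy)-6-[3,4-bis(benzyloxy)phenyl]-4-oxo-4H-pyran-2-yl}-4-hydroxy-2,3-dimethoxybuta-1,3-dien-1-one (dienylketene, ketene arm cis to the pyranonyl group) | O=C=C(OC)/C(OC)=C(/O)c1cc(=O)c(OCc2ccccc2)c(-c2ccc(OCc3ccccc3)c(OCc3ccccc3)c2)o1 | intermediate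
14 | 3-(benzyloxy)-2-[3,4-bis(benzyloxy)phenyl]-8-hydroxy-6,7-dimethoxy-4aH-chromene-4,5-dione (racemic, transient) | COC1=C(OC)C(=O)C2C(=O)C(OCc3ccccc3)=C(c3ccc(OCc4ccccc4)c(OCc4ccccc4)c3)OC2=C1O | intermediate
15 | 3-(benzyloxy)-2-[3,4-bis(benzyloxy)phenyl]-5,8-dihydroxy-6,7-dimethoxy-4H-chromen-4-one | COc1c(OC)c(O)c2oc(-c3ccc(OCc4ccccc4)c(OCc4ccccc4)c3)c(OCc3ccccc3)c(=O)c2c1O | intermediate
16 | 3-(benzyloxy)-2-[3,4-bis(benzyloxy)phenyl]-5-hydroxy-6,7,8-trimethoxy-4H-chromen-4-one | COc1c(OC)c(O)c2c(=O)c(OCc3ccccc3)c(-c3ccc(OCc4ccccc4)c(OCc4ccccc4)c3)oc2c1OC | intermediate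
17 | 2-(3,4-dihydroxyphenyl)-3,5-dihydroxy-6,7,8-trimethoxy-4H-chromen-4-one | COc1c(OC)c(O)c2c(=O)c(O)c(-c3ccc(O)c(O)c3)oc2c1OC | target

Total step count: 10 steps.
Longest linear sequence: 10 steps (from 1 and 2 through steps 1 to 10; dimethyl squarate 10 enters in step 7).

Steps most likely to fail

Step 7. The deprotonation may be incomplete or unselective (competing removal of C5–H with ring opening, or addition of the amide base or of the lithiated pyranone to a second pyranone), and the lithio species may decompose before it meets the squarate. The fallback uses only known flavonoid chemistry, sets out from compound 2 and comes back to the route at compound 17.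
- Claisen–Schmidt condensation of 2 with purchased 2'-hydroxy-3',4',5',6'-tetramethoxyacetophenone (CC(=O)c1c(O)c(OC)c(OC)c(OC)c1OC; KOH, EtOH, rt) would give (E)-3-[3,4-bis(benzyloxy)phenyl]-1-(2-hydroxy-3,4,5,6-tetramethoxyphenyl)prop-2-en-1-one F1.
- Oxidative cyclization (catalytic I2, DMSO, 130 °C) would convert it into 3',4'-bis(benzyloxy)-5,6,7,8-tetramethoxyflavone F2.
- Epoxidation of the C2=C3 bond with dimethyldioxirane (acetone/CH2Cl2, 0 °C) would give the flavone 2,3-epoxide F3, which is opened in the same flask by a trace of p-TsOH to 3',4'-bis(benzyloxy)-3-hydroxy-5,6,7,8-tetramethoxyflavone F4.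
- Chelation-directed cleavage of the peri 5-O-methyl group (AlCl3, MeCN, rt) would give 3',4'-bis(benzyloxy)-3,5-dihydroxy-6,7,8-trimethoxyflavone F5.
- Hydrogenolysis (H2, 10% Pd/C) then gives 17.

Step 8. The ketene may be intercepted by the free tertiary hydroxyl (lactonization) or by adventitious nucleophiles instead of undergoing electrocyclization, and the hydroquinone may be oxidized by air in the hot solution. The fallback sets out from compound 12 and comes back at compound 16. The tertiary alcohol is methylated first (MeI, Ag2O, MeCN, rt) to 4-{5-(benzyloxy)-6-[3,4-bis(benzyloxy)phenyl]-4-oxo-4H-pyran-2-yl}-2,3,4-trimethoxycyclobut-2-en-1-one F6. Its thermolysis (degassed toluene, 110 °C) follows the same ring opening and 6π closure but ends directly in the 8-O-methyl ether 16. No free hydroxyl then faces the ketene, no hydroquinone has to be handled, and step 9 falls away.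

Step 5. The acid-promoted isomerization may stall or divert (acetal hydrolysis and ring opening of the epoxy ketone outrunning the opening/elimination sequence, or partial loss of benzyl groups if the acid has to be forced); the alkaline epoxidation before it may also erode material through enolization at the benzylic C2–H. The fallback sets out from compound 6, bypasses 7 and comes back at compound 8. The extra oxygen is introduced under neutral conditions by dihydroxylation of the enone C4=C5 bond (catalytic OsO4, NMO, acetone/H2O, rt) to 2-[3,4-bis(benzyloxy)phenyl]-4,5-dihydroxy-6-methoxyoxan-3-one F7. Mild acid (catalytic p-TsOH, toluene, 80 °C) should then dehydrate the β-hydroxy ketone, eliminate methanol across C5–C6 and enolize to 8.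

Further compounds
F1 | step 7 | (E)-3-[3,4-bis(benzyloxy)phenyl]-1-(2-hydroxy-3,4,5,6-tetramethoxyphenyl)prop-2-en-1-one | COc1c(O)c(C(=O)/C=C/c2ccc(OCc3ccccc3)c(OCc3ccccc3)c2)c(OC)c(OC)c1OC
F2 | step 7 | 2-[3,4-bis(benzyloxy)phenyl]-5,6,7,8-tetramethoxy-4H-chromen-4-one | COc1c(OC)c(OC)c2c(=O)cc(-c3ccc(OCc4ccccc4)c(OCc4ccccc4)c3)oc2c1OC
F3 | step 7 | 2-[3,4-bis(benzyloxy)phenyl]-5,6,7,8-tetramethoxy-2,3-epoxy-2,3-dihydro-4H-chromen-4-one (racemic) | COc1c(OC)c(OC)c2c(c1OC)OC1(c3ccc(OCc4ccccc4)c(OCc4ccccc4)c3)OC1C2=O
F4 | step 7 | 2-[3,4-bis(benzyloxy)phenyl]-3-hydroxy-5,6,7,8-tetramethoxy-4H-chromen-4-one | COc1c(OC)c(OC)c2c(=O)c(O)c(-c3ccc(OCc4ccccc4)c(OCc4ccccc4)c3)oc2c1OC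
F5 | step 7 | 2-[3,4-bis(benzyloxy)phenyl]-3,5-dihydroxy-6,7,8-trimethoxy-4H-chromen-4-one | COc1c(OC)c(O)c2c(=O)c(O)c(-c3ccc(OCc4ccccc4)c(OCc4ccccc4)c3)oc2c1OC
F6 | step 8 | 4-{5-(benzyloxy)-6-[3,4-bis(benzyloxy)phenyl]-4-oxo-4H-pyran-2-yl}-2,3,4-trimethoxycyclobut-2-en-1-one (racemic) | COC1=C(OC)C(OC)(c2cc(=O)c(OCc3ccccc3)c(-c3ccc(OCc4ccccc4)c(OCc4ccccc4)c3)o2)C1=O
F7 | step 5 | 2-[3,4-bis(benzyloxy)phenyl]-4,5-dihydroxy-6-methoxyoxan-3-one (mixture of diastereomers) | COC1OC(c2ccc(OCc3ccccc3)c(OCc3ccccc3)c2)C(=O)C(O)C1O
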